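**Plan**
Retrosynthesis: ring C is cut at O1–C8a and at C4–C4a. This gives 3,4,5,6-tetramethoxybenzyne (ring A) and a keto ester holding C2, C3, C4, the C3 methoxy group and ring B. The keto ester is cut once more at C2–C3 (Claisen).
Enabling feature: ring A (C4a, C5, C6, C7, C8, C8a) carries OMe on C5, C6, C7 and C8. C5/C8 and C6/C7 are therefore mirror pairs about the midpoint of the C4a–C8a bond, the aryne across that bond has two identical carbons, and only one annulation product can form.
Forward: ring A is bought complete and armed as the ortho-silylaryl triflate (steps 1–4). Ring B arrives with the aroyl chloride and is joined to methyl methoxyacetate (step 5). Ring C, the only ring built, closes in step 6 and gives the target directly.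
Stereochemistry: the target has no stereocentre. The single centre of the keto ester is racemic and vanishes on enolisation, so only the enolate geometry (oxygen cis to the ester) counts.

Key step: step 6

Assumption: 1,2,3,4-tetramethoxybenzene, methyl methoxyacetate and 4-methoxybenzoyl chloride are taken as commercial, and the keto ester is used as the racemate.

**Step 1**
Reactants: 1 1,2,3,4-tetramethoxybenzene
Product: 4 2,3,4,5-tetramethoxyphenol, via aryllithium 2 (not isolated), via lithium aryltrimethoxyborate 3 (not isolated)
Conditions: n-BuLi, TMEDA, THF, 0 °C; B(OMe)3, −78 °C → rt; AcOH, 30% H2O2, 0 °C → rt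
Reagents that add atoms: hydrogen peroxide, OO (phenol oxygen of 4); n-butyllithium, [Li]CCCC (lithium of 2 and 3 only); trimethyl borate, COB(OC)OC (boron and its methoxy groups in 3 only)
Why: Directed ortho-metalation beside a methoxy group (the two free positions of 1 are equivalent), borylation and oxidative aryl shift from boron to oxygen form a standard one-flask arene hydroxylation, and the acetic acid medium keeps the electron-rich phenol protonated and less prone to further oxidation.

**Step 2**
Reactants: 4 2,3,4,5-tetramethoxyphenol
Product: 5 2-bromo-3,4,5,6-tetramethoxyphenol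
Conditions: NBS (1.0 equiv), CH2Cl2, −20 °C, dark
Reagents that add atoms: N-bromosuccinimide, O=C1CCC(=O)N1Br
Why: Electrophilic aromatic bromination of a phenol at its only free ring position, which lies ortho to the hydroxy group and para to a methoxy group, so one equivalent of NBS at low temperature should substitute before it oxidises.

**Step 3**
Reactants: 5 2-bromo-3,4,5,6-tetramethoxyphenol
Product: 6 (2-bromo-3,4,5,6-tetramethoxyphenoxy)trimethylsilane
Conditions: HN(SiMe3)2, THF, reflux; evaporation
Reagents that add atoms: hexamethyldisilazane, C[Si](C)(C)N[Si](C)(C)C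
Why: O-silylation of a phenol with hexamethyldisilazane needs no added base and should leave a silyl ether clean enough for use after removal of the volatiles.

**Step 4**
Reactants: 6 (2-bromo-3,4,5,6-tetramethoxyphenoxy)trimethylsilane
Product: 9 2,3,4,5-tetramethoxy-6-(trimethylsilyl)phenyl trifluoromethanesulfonate, via lithiated silyl ether 7 (not isolated), via lithium silylphenoxide 8 (not isolated)
Conditions: n-BuLi, THF, −78 °C; Tf2O, −78 → 0 °C
Reagents that add atoms: trifluoromethanesulfonic anhydride, O=S(=O)(OS(=O)(=O)C(F)(F)F)C(F)(F)F; n-butyllithium, [Li]CCCC (lithium of 7 and 8 only)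
Why: Bromine–lithium exchange, retro-Brook (1,3 O-to-C) silyl migration driven by the change from aryllithium to phenoxide, and O-triflation in the same flask are the standard way from ortho-bromophenols to ortho-silylaryl triflates, and the sequence tolerates flanking methoxy groups.

**Step 5**
Reactants: 10 methyl methoxyacetate; 11 4-methoxybenzoyl chloride
Product: 14 methyl 2-methoxy-3-(4-methoxyphenyl)-3-oxopropanoate (racemic), via lithium ester enolate 12 (not isolated), via lithium keto ester enolate 13 (not isolated)
Conditions: 10 (2.2 equiv), LiN(i-Pr)2 (2.1 equiv), THF, −78 °C; 11 (1.0 equiv), −78 → 0 °C; 1 M HCl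
Reagents that add atoms: lithium diisopropylamide, CC(C)N([Li])C(C)C (lithium of 12 and 13 only)
Why: Crossed Claisen condensation (C-acylation of a lithium ester enolate by a non-enolisable aroyl chloride), in which the second equivalent of 12 stores the more acidic product as its enolate 13 and so blocks a second acylation, while the new centre is racemic and of no consequence.

**Step 6**
Reactants: 9 2,3,4,5-tetramethoxy-6-(trimethylsilyl)phenyl trifluoromethanesulfonate; 14 methyl 2-methoxy-3-(4-methoxyphenyl)-3-oxopropanoate
Product: 18 3-methoxytangeretin (3,5,6,7,8,4'-hexamethoxyflavone), via cesium enolate 15 (not isolated), via 3,4,5,6-tetramethoxybenzyne 16 (not isolated), via ortho-aryloxy aryl anion 17 (not isolated)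
Conditions: 14 (1.5 equiv), CsF (5 equiv), 18-crown-6 (2 equiv), THF, 65 °C, slow addition of 9 (1.0 equiv)
Reagents that add atoms: cesium fluoride, [Cs+].[F-] (cesium of 15 and 17 only; no reagent atom remains in 18)
Why: Proposed new method: fluoride attacks the silicon of 9 and triflate departs to give the aryne 16, fluoride also deprotonates 14 to the enolate 15, the enolate oxygen adds to an aryne carbon (O1–C8a), and the ortho-aryl anion 17 so formed attacks the neighbouring ester carbonyl and expels methoxide (C4–C4a). The closest known reaction types are the aryne annulation of salicylate esters to xanthones, which runs through the same O-arylation and acyl capture with a phenoxide in place of an enolate, and the acyl-alkylation of arynes by keto ester enolates, which begins at carbon and is the competing pathway here. Ring C closes in the 6-exo-trig mode (aryl carbanion onto the ester C=O, ring atoms C4a, C8a, O1, C2, C3, C4), and no stereocentre is formed. Regioselectivity is not an issue because the two reactive carbons of 16 are equivalent by symmetry. The selectivity needed is O- over C-arylation, and it should be secured by the fully substituted enolate carbon (OMe, CO2Me, aroyl), by the methoxy group beside each aryne carbon, which makes a quaternary centre at that site very crowded, and by the crown-complexed cesium ion, which leaves the enolate oxygen free. The enolate should hold its oxygen cis to the ester, since the other geometry presses the anisyl ring against the ester, and THF, an excess of 15 and slow addition of 9 should hold back protonation of 17 and self-reaction of 16.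

**Compound list**
1 | 1,2,3,4-tetramethoxybenzene | COc1ccc(OC)c(OC)c1OC | starting material
2 | (2,3,4,5-tetramethoxyphenyl)lithium | [Li]c1cc(OC)c(OC)c(OC)c1OC | intermediate
3 | lithium trimethoxy(2,3,4,5-tetramethoxyphenyl)borate | [Li+].CO[B-](OC)(OC)c1cc(OC)c(OC)c(OC)c1OC | intermediate
4 | 2,3,4,5-tetramethoxyphenol | COc1cc(O)c(OC)c(OC)c1OC | intermediate
5 | 2-bromo-3,4,5,6-tetramethoxyphenol | COc1c(O)c(Br)c(OC)c(OC)c1OC | intermediate
6 | (2-bromo-3,4,5,6-tetramethoxyphenoxy)trimethylsilane | COc1c(O[Si](C)(C)C)c(Br)c(OC)c(OC)c1OC | intermediate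
7 | [2,3,4,5-tetramethoxy-6-(trimethylsilyloxy)phenyl]lithium | COc1c(O[Si](C)(C)C)c([Li])c(OC)c(OC)c1OC | intermediate
8 | lithium 2,3,4,5-tetramethoxy-6-(trimethylsilyl)phenoxide | [Li+].COc1c([O-])c([Si](C)(C)C)c(OC)c(OC)c1OC | intermediate
9 | 2,3,4,5-tetramethoxy-6-(trimethylsilyl)phenyl trifluoromethanesulfonate | COc1c(OC)c(OC)c(OS(=O)(=O)C(F)(F)F)c([Si](C)(C)C)c1OC | intermediate
10 | methyl methoxyacetate | COCC(=O)OC | starting material
11 | 4-methoxybenzoyl chloride | COc1ccc(C(Cl)=O)cc1 | starting material
12 | lithium 1,2-dimethoxyethen-1-olate (enolate of 10, chelated geometry drawn) | [Li+].CO/C=C(\[O-])OC | intermediate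
13 | lithium (E)-2,3-dimethoxy-1-(4-methoxyphenyl)-3-oxoprop-1-en-1-olate (enolate oxygen cis to the ester) | [Li+].COC(=O)/C(OC)=C(\[O-])c1ccc(OC)cc1 | intermediate
14 | methyl 2-methoxy-3-(4-methoxyphenyl)-3-oxopropanoate (racemic) | COC(=O)C(OC)C(=O)c1ccc(OC)cc1 | intermediate
15 | cesium (E)-2,3-dimethoxy-1-(4-methoxyphenyl)-3-oxoprop-1-en-1-olate (enolate oxygen cis to the ester) | [Cs+].COC(=O)/C(OC)=C(\[O-])c1ccc(OC)cc1 | intermediate
16 | 3,4,5,6-tetramethoxybenzyne | COC1=C(OC)C(OC)=C(OC)C#C1 | intermediate
17 | cesium 2-{[(E)-2,3-dimethoxy-1-(4-methoxyphenyl)-3-oxoprop-1-en-1-yl]oxy}-3,4,5,6-tetramethoxybenzen-1-ide | [Cs+].COC(=O)/C(OC)=C(\Oc1[c-]c(OC)c(OC)c(OC)c1OC)c1ccc(OC)cc1 | intermediate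
18 | 3-methoxytangeretin (3,5,6,7,8,4'-hexamethoxyflavone) | COc1ccc(-c2oc3c(OC)c(OC)c(OC)c(OC)c3c(=O)c2OC)cc1 | target

**Total step count:** 6
**Longest linear sequence:** 5 (steps 1, 2, 3, 4 and 6; step 5 is the second branch)

**Steps most likely to fail**

Step 6. The ambident enolate may attack the aryne through carbon. The aryl anion would then add to the ketone and the four-membered ring would fragment (acyl-alkylation). Alternatively the aryl anion may be protonated before it reaches the ester.
The fallback uses known chemistry and builds ring C on the intact phenol by a Baker–Venkataraman sequence. It sets out from 4 and 11 and returns at 18. Phenol 4 is acylated at its free ortho position with methoxyacetic acid in BF3·OEt2 (Friedel–Crafts/Fries-type acylation) to give 1-(2-hydroxy-3,4,5,6-tetramethoxyphenyl)-2-methoxyethan-1-one F1. Esterification with 11 in pyridine gives 2-(methoxyacetyl)-3,4,5,6-tetramethoxyphenyl 4-methoxybenzoate F2. KOH in pyridine moves the aroyl group onto the methylene carbon and gives 1-(2-hydroxy-3,4,5,6-tetramethoxyphenyl)-2-methoxy-3-(4-methoxyphenyl)propane-1,3-dione F3. Catalytic H2SO4 in AcOH then closes ring C by cyclodehydration to 18.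

Step 2. The para-methoxyphenol may be oxidised with loss of a methyl group (ipso attack of the brominating agent) instead of being substituted at the free position.
In the fallback both halogens go in before the oxygen. It sets out from 1, returns at 5, and makes step 1 unnecessary. Br2 (2 equiv) in AcOH converts 1 into 1,2-dibromo-3,4,5,6-tetramethoxybenzene F4. A single bromine–magnesium exchange with i-PrMgCl·LiCl at −20 °C gives (2-bromo-3,4,5,6-tetramethoxyphenyl)magnesium chloride F5. This is trapped with B(OMe)3 as dimethyl (2-bromo-3,4,5,6-tetramethoxyphenyl)boronate F6, which is oxidised in the same flask with H2O2 to 5.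

Step 5. The methoxyacetate enolate may self-condense, be acylated on oxygen, or the product may be acylated twice.
In the fallback the methoxy group is introduced last by carbenoid O–H insertion. It sets out from 11 and returns at 14. Compound 11 is combined with KO2CCH2CO2Me, MgCl2 and Et3N in MeCN (decarboxylative malonate acylation) to give methyl 3-(4-methoxyphenyl)-3-oxopropanoate F7. Regitz diazo transfer with 4-acetamidobenzenesulfonyl azide and Et3N gives methyl 2-diazo-3-(4-methoxyphenyl)-3-oxopropanoate F8. Catalytic Rh2(OAc)4 in CH2Cl2 with methanol then inserts the carbenoid into the O–H bond and delivers 14.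

**Further compounds**
F1 | step 6 | 1-(2-hydroxy-3,4,5,6-tetramethoxyphenyl)-2-methoxyethan-1-one | COCC(=O)c1c(O)c(OC)c(OC)c(OC)c1OC
F2 | step 6 | 2-(methoxyacetyl)-3,4,5,6-tetramethoxyphenyl 4-methoxybenzoate | COCC(=O)c1c(OC(=O)c2ccc(OC)cc2)c(OC)c(OC)c(OC)c1OC
F3 | step 6 | 1-(2-hydroxy-3,4,5,6-tetramethoxyphenyl)-2-methoxy-3-(4-methoxyphenyl)propane-1,3-dione (racemic, enolisable) | COC(C(=O)c1ccc(OC)cc1)C(=O)c1c(O)c(OC)c(OC)c(OC)c1OC
F4 | step 2 | 1,2-dibromo-3,4,5,6-tetramethoxybenzene | COc1c(Br)c(Br)c(OC)c(OC)c1OC
F5 | step 2 | (2-bromo-3,4,5,6-tetramethoxyphenyl)magnesium chloride | COc1c(Br)c([Mg]Cl)c(OC)c(OC)c1OC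
F6 | step 2 | dimethyl (2-bromo-3,4,5,6-tetramethoxyphenyl)boronate | COB(OC)c1c(Br)c(OC)c(OC)c(OC)c1OC
F7 | step 5 | methyl 3-(4-methoxyphenyl)-3-oxopropanoate | COC(=O)CC(=O)c1ccc(OC)cc1
F8 | step 5 | methyl 2-diazo-3-(4-methoxyphenyl)-3-oxopropanoate | COC(=O)C(=[N+]=[N-])C(=O)c1ccc(OC)cc1
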